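The acetylfilicinic ring (2-acetyl-3,5-dihydroxy-4,4-dimethyl-6-alkylcyclohexadienone) is read as a C-dimethylated tetraketide: C3–C4(Me2)–C5 is a dimethylmalonyl unit, and C6–C1–C2 with the acetyl group is acetylacetone. The key step unites the acetylacetone dianion with dimethyl dimethylmalonate by Claisen acylation (C5–C6) and, in the same flask, biomimetic Dieckmann closure (C2–C3) of the linear triketo ester. It gives the ring with gem-dimethyl, acetyl and free C6–H in one operation and is the only ring closure of the route. The other two rings derive from phlorobutyrophenone, and two formaldehyde Knoevenagel–Michael couplings install the methylene bridges.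

Key step: step 3

Remark: the target has no stereocentre and no stereogenic double bond, so it is achiral and no step has to set configuration; all trione rings are written as the enol tautomer of the given structure. Compound 1 is assumed to be a catalogue compound.

Step 1
Reactants: 1 phlorobutyrophenone
Product: 2 butyrylfilicinic acid
Conditions: NaOMe (2.2 equiv), MeI (2.1 equiv), MeOH, 0 °C → rt; then 1 M HCl
Reagents that add atoms: iodomethane CI
Why: Alkylative dearomatisation, in which the phloroglucinolate of 1 is C-methylated twice at the same ring carbon (the second methylation breaks aromaticity), with the limited charge of MeI meant to stop the reaction at the gem-dimethyl stage; no stereocentre is formed.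

Step 2
Reactants: 2 butyrylfilicinic acid, 1 phlorobutyrophenone
Product: 4 norflavaspidic acid BB, via methylidene trione 3 (not isolated)
Conditions: 1 (4 equiv), 37% aq. CH2O (1.0 equiv), 1% aq. KOH, 0 °C, 5 min; then 1 M HCl
Reagents that add atoms: formaldehyde C=O
Why: Knoevenagel condensation of the acidic ring CH of 2 with formaldehyde should give the ene-trione 3, to which the phloroglucinolate of 1 (in excess, so that mono-bridging prevails) adds through a ring carbon in a Michael (Friedel–Crafts-type) alkylation; no stereocentre is formed.

Step 3
Reactants: 5 acetylacetone, 6 dimethyl 2,2-dimethylmalonate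
Product: 8 acetylfilicinic acid, via linear triketo ester 7 (not isolated)
Conditions: 5, LDA (commercial solution, 3.1 equiv), THF, 0 °C; added to 6 (1.5 equiv) in THF, −78 °C → rt, then 50 °C; 1 M HCl
Reagents that add atoms: none
Why: The terminal carbanion of the dilithio dianion of 5 is acylated by one ester group of 6 (intermolecular Claisen condensation, loss of methoxide) to give the linear triketo ester 7 as its dianion, whose C6 (the carbon between the C5 and C7 carbonyls) then attacks the remaining ester carbonyl C1 and expels methoxide (Dieckmann cyclization). The closest known reaction types are the terminal acylation of β-diketone dianions by esters to 1,3,5-triketones and the biomimetic Claisen cyclization of 3,5,7-triketo esters to acylphloroglucinols, here run with the two C-methyl groups already in place. The six-membered carbocycle closes in a 6-(enolexo)-exo-trig mode, and deprotonation of the product to its doubly stabilized dianion should make the closure irreversible. No stereocentre is formed, the product being achiral. The step needs terminal instead of central acylation of 5, which the dianion secures because its last-formed CH2 carbanion is the most nucleophilic site, and Claisen instead of aldol cyclization, which the substrate secures because the quaternary C2 of 7 cannot enolize, the alternative C-acylation would give a four-membered ring, and no methyl carbanion is present at three equivalents of base. Addition of the dianion to an excess of 6 suppresses double acylation of the malonate, and any enol lactone from O-acylation is reopened by methoxide and funnels to 8.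

Step 4
Reactants: 4 norflavaspidic acid BB, 8 acetylfilicinic acid
Product: 10 filixic acid ABB, via methylidene trione 9 (not isolated)
Conditions: 8 (2 equiv), 37% aq. CH2O (1.2 equiv), 1% aq. KOH, 0 °C, 5 min; then 1 M HCl
Reagents that add atoms: formaldehyde C=O
Why: The same Knoevenagel–Michael methylene bridging, in which 8 condenses with formaldehyde to the ene-trione 9 and this is trapped by the only unsubstituted nucleophilic carbon of 4 (the aromatic CH between two hydroxyl groups), the short contact time at 0 °C limiting retro-Michael exchange of the existing bridge; no stereocentre is formed.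

Compound list
1 | 1-(2,4,6-trihydroxyphenyl)butan-1-one (phlorobutyrophenone) | CCCC(=O)c1c(O)cc(O)cc1O | starting material
2 | 2-butanoyl-3,5-dihydroxy-4,4-dimethylcyclohexa-2,5-dien-1-one (butyrylfilicinic acid) | CCCC(=O)C1=C(O)C(C)(C)C(O)=CC1=O | intermediate
3 | 2-butanoyl-3-hydroxy-4,4-dimethyl-6-methylidenecyclohex-2-ene-1,5-dione (methylidene trione; formed and consumed in step 2) | CCCC(=O)C1=C(O)C(C)(C)C(=O)C(=C)C1=O | intermediate
4 | 2-butanoyl-6-[(3-butanoyl-2,4,6-trihydroxyphenyl)methyl]-3,5-dihydroxy-4,4-dimethylcyclohexa-2,5-dien-1-one (norflavaspidic acid BB) | CCCC(=O)C1=C(O)C(C)(C)C(O)=C(Cc2c(O)cc(O)c(C(=O)CCC)c2O)C1=O | intermediate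
5 | pentane-2,4-dione (acetylacetone) | CC(=O)CC(C)=O | starting material
6 | dimethyl 2,2-dimethylpropanedioate (dimethyl dimethylmalonate) | COC(=O)C(C)(C)C(=O)OC | starting material
7 | methyl 2,2-dimethyl-3,5,7-trioxooctanoate (linear triketo ester; formed and consumed in step 3) | COC(=O)C(C)(C)C(=O)CC(=O)CC(C)=O | intermediate
8 | 2-acetyl-3,5-dihydroxy-4,4-dimethylcyclohexa-2,5-dien-1-one (acetylfilicinic acid) | CC(=O)C1=C(O)C(C)(C)C(O)=CC1=O | intermediate
9 | 2-acetyl-3-hydroxy-4,4-dimethyl-6-methylidenecyclohex-2-ene-1,5-dione (methylidene trione; formed and consumed in step 4) | CC(=O)C1=C(O)C(C)(C)C(=O)C(=C)C1=O | intermediate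
10 | 2-acetyl-6-({3-butanoyl-5-[(5-butanoyl-2,4-dihydroxy-3,3-dimethyl-6-oxocyclohexa-1,4-dien-1-yl)methyl]-2,4,6-trihydroxyphenyl}methyl)-3,5-dihydroxy-4,4-dimethylcyclohexa-2,5-dien-1-one (filixic acid ABB) | CCCC(=O)C1=C(O)C(C)(C)C(O)=C(Cc2c(O)c(CC3=C(O)C(C)(C)C(O)=C(C(C)=O)C3=O)c(O)c(C(=O)CCC)c2O)C1=O | target

Total step count: 4
Longest linear sequence: 3 steps (1 → 2 → 4 → 10, steps 1, 2 and 4); step 3 is a one-step branch that joins at step 4.

Steps most likely to fail

1. Step 4. Under alkali the existing methylene bridge of 4 can undergo retro-Michael/Michael exchange, which redistributes the acylfilicinic units over the central ring. In addition, 9 can be consumed by self-coupling with excess 8. The fallback sets out from 8 and returns at 10. Compound 8 is aminomethylated at its ring CH with dimethylmethylideneammonium iodide (CH2Cl2, rt) to the Mannich base 2-acetyl-6-[(dimethylamino)methyl]-3,5-dihydroxy-4,4-dimethylcyclohexa-2,5-dien-1-one F2. F2 is then heated with 4 (1 equiv) in dioxane at 90 °C without added base. Thermal loss of dimethylamine should release 9 slowly, with 4 as the only carbon nucleophile present, and give 10 without free 8 and without alkali.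

2. Step 3. The sequence may stall at the open-chain stage, or be diverted by acylation of both ester groups of 6 by two dianions or by O-acylation to an enol lactone. The fallback sets out from 5 and returns at 8. Compound 5 is C-acylated at its central carbon with purchased methyl 3-chloro-2,2-dimethyl-3-oxopropanoate under soft enolization (MgCl2, pyridine, CH2Cl2, 0 °C → rt) to give methyl 4-acetyl-2,2-dimethyl-3,5-dioxohexanoate F1. LDA (2.2 equiv, THF, −78 °C → rt) then forms the dianion at one of the two equivalent acetyl methyl groups, which closes onto the ester in a Dieckmann cyclization. Six is the only ring size open to this substrate, and no aldol mode exists. Acidification should give 8; the same ring is still the only one closed in the route, now through its CH2–C(=O) bond.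

3. Step 2. The methylene unit may be distributed statistically, by self-coupling of 2 through 3 and by double bridging of 1. The fallback sets out from 2 and returns at 4. Compound 2 is aminomethylated with dimethylmethylideneammonium iodide (CH2Cl2, rt) to 2-butanoyl-6-[(dimethylamino)methyl]-3,5-dihydroxy-4,4-dimethylcyclohexa-2,5-dien-1-one F3. F3 is then heated with 1 (3 equiv) in dioxane at 90 °C. Since no free 2 is present, 3 generated by loss of dimethylamine can only be trapped by 1, and the excess of 1 disfavours a second bridging, so 4 should result.

Further compounds
F1 | step 3 | methyl 4-acetyl-2,2-dimethyl-3,5-dioxohexanoate | COC(=O)C(C)(C)C(=O)C(C(C)=O)C(C)=O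
F2 | step 4 | 2-acetyl-6-[(dimethylamino)methyl]-3,5-dihydroxy-4,4-dimethylcyclohexa-2,5-dien-1-one | CC(=O)C1=C(O)C(C)(C)C(O)=C(CN(C)C)C1=O
F3 | step 2 | 2-butanoyl-6-[(dimethylamino)methyl]-3,5-dihydroxy-4,4-dimethylcyclohexa-2,5-dien-1-one | CCCC(=O)C1=C(O)C(C)(C)C(O)=C(CN(C)C)C1=O
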